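Ring A is cut at C1–C10 and C3–C4 (labdane numbering). What remains, ring B with C20 on C10 and the gem-dimethyl carbon C4 on C5, is the skeleton of (+)-verbenone: there C4 is the cyclobutane carbon tied to C5 and C7, and C10 is the enone β-carbon. The key step exploits these two quaternary centres flanking C5. An allyl unit is added to C10; Lewis-acid cleavage of the strained C7–C4 bond beside the C8 carbonyl then releases a tertiary C4 cation that the allyl terminus captures. One operation turns a pinane enone into the trans-decalin. The C9 side chain is attached first; the C8 ketone finally becomes the C7=C8 acid.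

Key step: step 4

Remark (numbering): labdane-type labels are used for every compound. Ring A = C1–C5 + C10; ring B = C5–C10; C4 carries the two methyls, C10 the methyl C20, C8 the carboxyl carbon C17, C9 the chain C11–C14 (methyl C16 on C13, ester oxygen on C14). In verbenone 4: C8 = carbonyl, C9 = α-CH, C10 = β-carbon with C20, C5 and C7 = bridgeheads, C6 = CH2 bridge, C4 = CMe2 bridge.

Remark (assumption): (1R,5R)-(+)-verbenone and (R)-2-methylbutane-1,4-diol are taken as commercial. The C2 chloride of 13 is drawn as the equatorial epimer expected from anti addition; either epimer serves, since C2 loses its substituent in step 5.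

Step 1
Reactants: 1 (R)-2-methylbutane-1,4-diol
Product: 3 (5R)-5-methyl-1,3,2-dioxathiepane 2,2-dioxide (cyclic sulfate), via cyclic sulfite 2 (not isolated)
Conditions: SOCl2, CH2Cl2, 0 °C → reflux; then RuCl3·xH2O (cat.), NaIO4, MeCN–H2O, 0 °C
Reagents that add atoms: thionyl chloride O=S(Cl)Cl; sodium periodate [Na+].[O-]I(=O)(=O)=O
Why: Cyclic sulfate synthesis from a diol: SOCl2 should close the seven-membered cyclic sulfite 2 and catalytic RuO4 (from RuCl3/NaIO4) should oxidise sulfur to the sulfate, the C13 stereocentre not being involved.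

Step 2
Reactants: 4 (1R,5R)-(+)-verbenone; 3 cyclic sulfate
Product: 8 C9-[(3R)-4-hydroxy-3-methylbutyl]verbenone, via lithium dienolate 5 (not isolated), via deconjugated lithium alkyl sulfate 6 (not isolated), via conjugated lithium alkyl sulfate 7 (not isolated)
Conditions: LiN(i-Pr)2, THF, −78 °C; 3, −78 → 0 °C; DBU (cat.), rt; then H2SO4 (cat.), H2O, THF, rt
Reagents that add atoms: none
Why: Vinylogous deprotonation of 4 (its only α'-hydrogen is at a bridgehead) should give extended enolate 5, which is C-alkylated at the α-carbon C9 by SN2 opening of 3 at its unbranched O–CH2 (future C11); DBU returns the double bond of 6 into conjugation (7, erasing the transient C9 centre) and acid hydrolysis of the sulfate monoester frees the alcohol, so no new stereocentre remains and C13 comes unchanged from 1.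

Step 3
Reactants: 8 C9-[(3R)-4-hydroxy-3-methylbutyl]verbenone
Product: 9 isobutyrate ester of 8
Conditions: i-PrCOCl, pyridine, DMAP (cat.), CH2Cl2, 0 °C → rt
Reagents that add atoms: isobutyryl chloride CC(C)C(=O)Cl
Why: DMAP-catalysed acylation of the primary alcohol installs the isobutyrate of the target, which also masks the hydroxyl against TiCl4; no stereocentre is affected.

Step 4
Reactants: 9 isobutyrate ester of 8; 10 allyltrimethylsilane
Product: 13 (2S,5S,9R,10S)-2-chloro-8-oxo trans-decalin isobutyrate, via trichlorotitanium enolate 11 (not isolated), via allyl pinanone 12 (not isolated)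
Conditions: TiCl4 (2.5 equiv), 10 (1.3 equiv), CH2Cl2, −78 °C; then i-PrOH (2 equiv), −78 → 0 °C; then H2O
Reagents that add atoms: titanium tetrachloride Cl[Ti](Cl)(Cl)Cl
Why: Proposed new method: TiCl4 activates enone 9 for Hosomi–Sakurai 1,4-allylation at C10 by 10 (titanium enolate 11); protonolysis by i-PrOH/HCl releases ketone 12, whose TiCl4-bound C8 carbonyl then serves as electron sink for Grob-type heterolysis of the strained C7–C4 cyclobutane bond, and the tertiary C4 cation is captured by the allyl terminus C3 with chloride adding to C2. The closest known reactions are the Hosomi–Sakurai conjugate allylation of β,β-disubstituted enones, the Lewis-acid opening of pinanone cyclobutanes to 4-isopropenyl- or 4-(2-halopropan-2-yl)cyclohexanones, and chloride-terminated Prins-type cation–olefin cyclisations; their union in one flask is new. Ring A closes in a 6-endo-trig (Markovnikov) cation–olefin mode through a chair transition state, while the four-membered ring is opened, not closed. C10 is set by attack of the silane on the enone face anti to the CMe2 bridge, which places C1 trans to C4 on ring B so that, with the untouched C5 centre of verbenone, only the trans-decalin can form; C9 is set by protonation from the same open face (also the equatorial, thermodynamically preferred epimer), and the equatorial C2 chloride from anti addition is removed in step 5. The step needs allylation to precede ring opening (run at −78 °C before any proton source is added; once C10 is sp3 only the C7–C4 bond α to the carbonyl is activated), 6-endo over 5-exo closure (secondary versus primary cation), and cyclisation over loss of the C5 proton or external capture (six-membered chair closure; HCl destroys the small excess of 10 before warming).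

Step 5
Reactants: 13 (2S,5S,9R,10S)-2-chloro-8-oxo trans-decalin isobutyrate
Product: 14 (5S,9R,10S)-8-oxo trans-decalin isobutyrate
Conditions: Bu3SnH, AIBN (cat.), PhMe, 100 °C
Reagents that add atoms: none
Why: Radical chain dehalogenation with tin hydride: Bu3Sn• abstracts chlorine and the secondary C2 radical is quenched by Bu3SnH, leaving ketone and ester untouched and removing the C2 stereocentre.

Step 6
Reactants: 14 (5S,9R,10S)-8-oxo trans-decalin isobutyrate
Product: 16 Δ7 enol triflate (C8–OTf), via potassium enolate 15 (not isolated)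
Conditions: KN(SiMe3)2, THF, −78 °C; PhNTf2, −78 → 0 °C
Reagents that add atoms: N-phenylbis(trifluoromethanesulfonimide) O=S(=O)(N(c1ccccc1)S(=O)(=O)C(F)(F)F)C(F)(F)F
Why: Kinetic enolate formation and O-sulfonylation: the hindered amide should remove a proton from the C7 methylene rather than the tertiary C9–H next to quaternary C10 (or the less acidic isobutyrate α-H), and PhNTf2 traps enolate 15 as the Δ7 enol triflate without epimerising C9.

Step 7
Reactants: 16 Δ7 enol triflate (C8–OTf)
Product: 18 (1R,4aS,8aS)-1-[(3R)-3-methyl-4-(2-methylpropanoyloxy)butyl]-5,5,8a-trimethyl-1,4,4a,5,6,7,8,8a-octahydronaphthalene-2-carboxylic acid (target), via mixed acetic anhydride 17 (not isolated)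
Conditions: Pd(OAc)2 (5 mol %), dppf (10 mol %), CO (1 atm), KOAc, DMSO, 60 °C; then H2O, dilute HCl
Reagents that add atoms: carbon monoxide [C-]#[O+]; potassium acetate CC(=O)[O-].[K+]
Why: Pd-catalysed hydroxycarbonylation of a vinyl triflate: oxidative addition to zerovalent palladium, CO insertion and acetate capture should give mixed anhydride 17, hydrolysed on work-up to the C7=C8 acid, the weakly basic acetate leaving the isobutyrate and all stereocentres untouched.

Compound list
1 | (R)-2-methylbutane-1,4-diol | OC[C@H](C)CCO | starting material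
2 | (5R)-5-methyl-1,3,2-dioxathiepane 2-oxide (cyclic sulfite, both sulfur epimers) | O=S1OC[C@H](C)CCO1 | intermediate
3 | (5R)-5-methyl-1,3,2-dioxathiepane 2,2-dioxide (cyclic sulfate) | O=S1(=O)OC[C@H](C)CCO1 | intermediate
4 | (1R,5R)-(+)-verbenone, (1R,5R)-4,6,6-trimethylbicyclo[3.1.1]hept-3-en-2-one | CC1=CC(=O)[C@@H]2C[C@H]1C2(C)C | starting material
5 | lithium dienolate of 4 (O–C8=C9–C10=C20H2, bridgeheads unchanged) | C=C1C=C([O-])[C@@H]2C[C@H]1C2(C)C.[Li+] | intermediate
6 | lithium sulfate monoester of the C9-alkylated deconjugated ketone (C10=C20H2 exocyclic, chain on C9 anti to the CMe2 bridge) | C=C1[C@H](CC[C@@H](C)COS(=O)(=O)[O-])C(=O)[C@@H]2C[C@H]1C2(C)C.[Li+] | intermediate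
7 | lithium sulfate monoester of the C9-alkylated conjugated enone | CC1=C(CC[C@@H](C)COS(=O)(=O)[O-])C(=O)[C@@H]2C[C@H]1C2(C)C.[Li+] | intermediate
8 | C9-[(3R)-4-hydroxy-3-methylbutyl]verbenone (bridgeheads as in 4) | CC1=C(CC[C@@H](C)CO)C(=O)[C@@H]2C[C@H]1C2(C)C | intermediate
9 | isobutyrate of 8: (2R)-2-methyl-4-(verbenon-C9-yl)butyl 2-methylpropanoate | CC1=C(CC[C@@H](C)COC(=O)C(C)C)C(=O)[C@@H]2C[C@H]1C2(C)C | intermediate
10 | allyltrimethylsilane | C=CC[Si](C)(C)C | starting material
11 | trichlorotitanium enolate (C8=C9) of 12 | C=CC[C@]1(C)C(CC[C@@H](C)COC(=O)C(C)C)=C(O[Ti](Cl)(Cl)Cl)[C@@H]2C[C@H]1C2(C)C | intermediate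
12 | C10-allyl pinanone: cyclobutane intact, allyl on C10 anti and C20 syn to the CMe2 bridge, C9 chain syn to the bridge | C=CC[C@]1(C)[C@@H](CC[C@@H](C)COC(=O)C(C)C)C(=O)[C@@H]2C[C@H]1C2(C)C | intermediate
13 | (2S,5S,9R,10S)-2-chloro-4,4,10-trimethyl-9-[(3R)-4-(isobutyryloxy)-3-methylbutyl]-trans-decalin-8-one (5α-H, 9β-chain, 10β-methyl, equatorial 2α-Cl) | CC(C)C(=O)OC[C@H](C)CC[C@H]1C(=O)CC[C@H]2C(C)(C)C[C@H](Cl)C[C@]12C | intermediate
14 | (5S,9R,10S)-4,4,10-trimethyl-9-[(3R)-4-(isobutyryloxy)-3-methylbutyl]-trans-decalin-8-one | CC(C)C(=O)OC[C@H](C)CC[C@H]1C(=O)CC[C@H]2C(C)(C)CCC[C@]12C | intermediate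
15 | potassium Δ7-enolate of 14 | CC(C)C(=O)OC[C@H](C)CC[C@H]1C([O-])=CC[C@H]2C(C)(C)CCC[C@]12C.[K+] | intermediate
16 | Δ7 enol triflate of 14 (C8–OSO2CF3, C7=C8) | CC(C)C(=O)OC[C@H](C)CC[C@H]1C(OS(=O)(=O)C(F)(F)F)=CC[C@H]2C(C)(C)CCC[C@]12C | intermediate
17 | mixed anhydride of 18 with acetic acid | CC(C)C(=O)OC[C@H](C)CC[C@H]1C(C(=O)OC(C)=O)=CC[C@H]2C(C)(C)CCC[C@]12C | intermediate
18 | (1R,4aS,8aS)-1-[(3R)-3-methyl-4-(2-methylpropanoyloxy)butyl]-5,5,8a-trimethyl-1,4,4a,5,6,7,8,8a-octahydronaphthalene-2-carboxylic acid | CC(C)C(=O)OC[C@H](C)CC[C@H]1C(C(=O)O)=CC[C@H]2C(C)(C)CCC[C@]12C | target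

Total step count: 7. Longest linear sequence: 7 steps (1 → 3 → 8 → 9 → 13 → 14 → 16 → 18; 6 steps from verbenone 4).

Steps most likely to fail

Step 4 (labelled). The cyclobutane may ionise before the conjugate allylation has taken place (vinylogous opening of the enone). The C4 cation may lose the C5 proton, which would erase the C5 centre, or be captured externally faster than the 6-endo closure. The fallback uses known reactions only and sets out from 9. Copper-mediated conjugate addition of CH2=CHMgBr (CuBr·SMe2, Me3SiCl, THF, −78 °C) anti to the bridge should give the C10-vinyl pinanone F1. Dry HCl in CH2Cl2 opens the cyclobutane, as for nopinone-type ketones, to the ring-opened tertiary chloride F2. Allylation of this tertiary chloride with 10 and TiCl4 at −78 °C, where the hindered C8 ketone should not react, gives the diene ketone F3. Ring-closing metathesis with the second-generation Grubbs catalyst RuCl2(=CHPh)(H2IMes)(PCy3) closes ring A at C1=C2 to the Δ1 olefin F4. Hydrogenation (H2, Pd/C, EtOAc) returns to the route at 14.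

Step 2. The hard sulfate electrophile may alkylate the extended enolate on oxygen or at C20, may alkylate twice, or may be opened at its branched end. The fallback sets out from 3 and 4 and uses a softer electrophile that already carries the final ester. NaI in acetone opens 3 at the unbranched carbon to sodium (2R)-4-iodo-2-methylbutyl sulfate F5. Acid hydrolysis (cat. H2SO4, H2O, THF) gives (2R)-4-iodo-2-methylbutan-1-ol F6. Acylation (i-PrCOCl, pyridine) gives (2R)-4-iodo-2-methylbutyl 2-methylpropanoate F7. Dienolate 5 (from 4 with LiN(i-Pr)2, THF/DMPU, −78 → 0 °C) is alkylated at C9 by F7 to the deconjugated C9-alkylated ester ketone F8. DBU moves the double bond into conjugation and the sequence comes back to the route at 9, passing over 8.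

Step 7. Oxidative addition and CO insertion at the hindered, fully substituted vinyl triflate may be slow, so that S–O cleavage of the triflate back to the ketone, or acyl exchange at the side-chain ester, competes. The fallback sets out from 16. Pd-catalysed reductive carbonylation (Pd(PPh3)4, CO 1 atm, Bu3SnH, THF, 50 °C) should give the Δ7-8-carbaldehyde F9. Pinnick oxidation (NaClO2, NaH2PO4, 2-methyl-2-butene, t-BuOH–H2O) comes back to the route at 18.

Further compounds
F1 | step 4 | C10-vinyl pinanone (vinyl on C10 anti to the CMe2 bridge, otherwise as 12) | C=C[C@]1(C)[C@@H](CC[C@@H](C)COC(=O)C(C)C)C(=O)[C@@H]2C[C@H]1C2(C)C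
F2 | step 4 | ring-opened tertiary chloride: ring-B 8-ketone with 2-chloropropan-2-yl on C5 and vinyl on C10 | CC(C)C(=O)OC[C@H](C)CC[C@H]1C(=O)CC[C@@H](C(C)(C)Cl)[C@]1(C)C=C
F3 | step 4 | diene ketone: C5–C(CH3)2–CH2CH=CH2 and C10–CH=CH2 | CC(C)C(=O)OC[C@H](C)CC[C@H]1C(=O)CC[C@@H](C(C)(C)CC=C)[C@]1(C)C=C
F4 | step 4 | Δ1 olefin of 14 (C1=C2) | CC(C)C(=O)OC[C@H](C)CC[C@H]1C(=O)CC[C@H]2C(C)(C)CC=C[C@]12C
F5 | step 2 | sodium (2R)-4-iodo-2-methylbutyl sulfate | [Na+].[O-]S(=O)(=O)OC[C@H](C)CCI
F6 | step 2 | (2R)-4-iodo-2-methylbutan-1-ol | OC[C@H](C)CCI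
F7 | step 2 | (2R)-4-iodo-2-methylbutyl 2-methylpropanoate | CC(C)C(=O)OC[C@H](C)CCI
F8 | step 2 | deconjugated C9-alkylated verbenone ester (C10=C20H2 exocyclic, chain anti to the CMe2 bridge) | C=C1[C@H](CC[C@@H](C)COC(=O)C(C)C)C(=O)[C@@H]2C[C@H]1C2(C)C
F9 | step 7 | Δ7-8-carbaldehyde (enal corresponding to 18) | CC(C)C(=O)OC[C@H](C)CC[C@H]1C(C=O)=CC[C@H]2C(C)(C)CCC[C@]12C
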